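**Plan**
- Retrosynthesis: first the three O–Si bonds are cut. Then C2–C3 and C4–C4a of ring C are cut in one event, which removes C3/C4 as ethoxyacetylene and leaves C2 as an acetal carbon on O1. That acetal goes back to an aryl ester, then to a phenol and a benzoic acid. Last, the ring A C8–CH2 bond and the bond between the lavandulyl stereocentre and its prenyl CH2 are cut.
- Enabling feature: C2 is a benzylic carbon that carries O1 and the 2,4-dioxygenated ring B, so it can be an oxocarbenium carbon. O1=C2 together with C8a=C4a of the phloroglucinol ring A is then a cationic 2-oxadiene, and C4a (ortho to O1 and O5, para to O7) is the only free carbon next to O1.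
- Forward: rings A and B are bought. The lavandulyl iodide (4 steps) is coupled to a ring A bromide, ring B is attached as an ester at O1 and reduced to the acetoxy acetal, and ring C is formed last by annulation with ethoxyacetylene. Desilylation follows.
- Stereochemistry: the lavandulyl centre comes from an oxazolidinone auxiliary (dienolate alkylation); C2 comes from the chiral counter-anion in the ring C annulation.

Key step: step 11

Remark: which enantiomer of the chiral acid in step 11 gives the (2S) face cannot be predicted with confidence; a first run settles the choice.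

Step 1
Reactants: 1 (S)-4-benzyl-1,3-oxazolidin-2-one; 2 3-methylbut-2-enoyl chloride
Product: 4 (S)-4-benzyl-3-(3-methylbut-2-enoyl)-1,3-oxazolidin-2-one, via lithium salt 3 (not isolated)
Conditions: n-BuLi, THF, −78 °C; then 2, −78 → 0 °C
Reagents that add atoms: none
Why: N-acylation of a lithiated oxazolidinone with an acid chloride is routine and forms no stereocentre.

Step 2
Reactants: 4 (S)-4-benzyl-3-(3-methylbut-2-enoyl)-1,3-oxazolidin-2-one; 5 1-bromo-3-methylbut-2-ene (prenyl bromide)
Product: 7 (S)-4-benzyl-3-[(2S)-5-methyl-2-(prop-1-en-2-yl)hex-4-enoyl]-1,3-oxazolidin-2-one, via sodium dienolate 6 (not isolated)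
Conditions: NaN(SiMe3)2, THF, −78 °C; then 5, −78 → −40 °C
Reagents that add atoms: none
Why: Evans alkylation in its deconjugative form: the chelated (Z)-dienolate is alkylated at the alpha carbon by the allylic bromide on the face opposite to the benzyl group of the auxiliary, which sets the (S) centre and moves the double bond out of conjugation.

Step 3
Reactants: 7 (S)-4-benzyl-3-[(2S)-5-methyl-2-(prop-1-en-2-yl)hex-4-enoyl]-1,3-oxazolidin-2-one
Product: 8 (S)-lavandulol [(2S)-5-methyl-2-(prop-1-en-2-yl)hex-4-en-1-ol]
Conditions: LiBH4, MeOH (1 equiv), Et2O, 0 °C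
Reagents that add atoms: none
Why: Reductive cleavage of the N-acyl oxazolidinone by borohydride should give the primary alcohol and return the auxiliary without touching the isolated olefins or the allylic stereocentre.

Step 4
Reactants: 8 (S)-lavandulol
Product: 9 (S)-lavandulyl iodide [(2S)-1-iodo-5-methyl-2-(prop-1-en-2-yl)hex-4-ene]
Conditions: I2, PPh3, imidazole, CH2Cl2, 0 °C
Reagents that add atoms: iodine, II
Why: Appel-type iodination displaces the activated primary oxygen at CH2 by SN2, so the neighbouring stereocentre is not involved.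

Step 5
Reactants: 10 phloroglucinol (benzene-1,3,5-triol)
Product: 11 3,5-bis(tert-butyldimethylsilyloxy)phenol
Conditions: TBSCl (2.0 equiv), imidazole, DMF, 0 °C
Reagents that add atoms: tert-butyldimethylsilyl chloride, CC(C)(C)[Si](C)(C)Cl
Why: Silylation of a symmetric triol with two equivalents should give the bis-ether as the main component of a statistical mixture, from which mono- and tris-ethers are separated and recycled.

Step 6
Reactants: 11 3,5-bis(tert-butyldimethylsilyloxy)phenol
Product: 12 2-bromo-3,5-bis(tert-butyldimethylsilyloxy)phenol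
Conditions: NBS (1.0 equiv), i-Pr2NH (10 mol %), CH2Cl2, −78 → −40 °C
Reagents that add atoms: N-bromosuccinimide, O=C1CCC(=O)N1Br
Why: Amine-catalysed electrophilic bromination delivers bromine ortho to the free OH through a hydrogen-bonded N-bromoamine; the two ortho positions are equivalent and the only other free carbon lies between two bulky silyloxy groups.

Step 7
Reactants: 9 (S)-lavandulyl iodide; 12 2-bromo-3,5-bis(tert-butyldimethylsilyloxy)phenol
Product: 14 3,5-bis(tert-butyldimethylsilyloxy)-2-[(2R)-5-methyl-2-(prop-1-en-2-yl)hex-4-en-1-yl]phenol, via lavandulylzinc iodide 13 (not isolated)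
Conditions: Zn dust, LiCl, THF, 40 °C (9 to 13); then 12, Pd(OAc)2 (2 mol %), SPhos (2-dicyclohexylphosphino-2′,6′-dimethoxybiphenyl, 4 mol %), THF, 25 °C, 13 added slowly
Reagents that add atoms: none
Why: Negishi coupling of a primary alkylzinc halide with an aryl bromide; with this ligand and slow addition the cross-coupling should outrun protonation of the zinc reagent by the phenol, and the stereocentre is beta to the metal and not touched (its descriptor changes from S to R only because the CH2 substituent changes priority).

Step 8
Reactants: 15 4-hydroxy-2-methoxybenzoic acid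
Product: 17 4-(tert-butyldimethylsilyloxy)-2-methoxybenzoic acid, via bis-silyl compound 16 (not isolated)
Conditions: TBSCl (2.2 equiv), imidazole, DMF, rt; then AcOH–THF–H2O, rt
Reagents that add atoms: tert-butyldimethylsilyl chloride, CC(C)(C)[Si](C)(C)Cl
Why: Silylation of phenol and acid followed by hydrolysis of the much more labile silyl ester leaves the aryl silyl ether in place.

Step 9
Reactants: 14 3,5-bis(tert-butyldimethylsilyloxy)-2-[(2R)-5-methyl-2-(prop-1-en-2-yl)hex-4-en-1-yl]phenol; 17 4-(tert-butyldimethylsilyloxy)-2-methoxybenzoic acid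
Product: 18 3,5-bis(tert-butyldimethylsilyloxy)-2-[(2R)-5-methyl-2-(prop-1-en-2-yl)hex-4-en-1-yl]phenyl 4-(tert-butyldimethylsilyloxy)-2-methoxybenzoate
Conditions: DCC, DMAP (cat.), CH2Cl2, 0 °C → rt
Reagents that add atoms: none
Why: Steglich esterification acylates the phenol under neutral conditions that spare the silyl ethers and olefins, and it forms the O1–C2 bond at the ester oxidation level.

Step 10
Reactants: 18 the aryl benzoate from step 9
Product: 20 acetoxy[4-(tert-butyldimethylsilyloxy)-2-methoxyphenyl]methyl aryl ether (the aryl group is that of phenol 14; both epimers at the acetal carbon), via aluminium hemiacetal 19 (not isolated)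
Conditions: i-Bu2AlH, CH2Cl2, −78 °C; then pyridine, DMAP, Ac2O, −78 → −20 °C
Reagents that add atoms: acetic anhydride, CC(=O)OC(C)=O
Why: Reductive acetylation of an ester: one hydride adds to the aryl ester at −78 °C and the tetrahedral aluminium hemiacetal is acetylated in situ before it can collapse; the acetal carbon forms as a mixture of epimers, which does not matter because it becomes planar in step 11.

Step 11
Reactants: 20 the alpha-acetoxy ether from step 10; 21 ethoxyacetylene (ethoxyethyne)
Product: 24 (2S)-5,7-bis(tert-butyldimethylsilyloxy)-2-[4-(tert-butyldimethylsilyloxy)-2-methoxyphenyl]-8-[(2R)-5-methyl-2-(prop-1-en-2-yl)hex-4-en-1-yl]chroman-4-one, via oxocarbenium ion 22 (not isolated), via 4-ethoxy-2H-chromene 23 (not isolated)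
Conditions: 3,3′-bis(2,4,6-triisopropylphenyl)-1,1′-binaphthyl-2,2′-diyl N-triflylphosphoramide (C51H57F3NO5PS, 10 mol %, enantiomer chosen for the (2S) configuration of 24), 21 (3 equiv, added slowly), toluene, −60 °C; then aq. oxalic acid, THF, 0 °C
Reagents that add atoms: water, O
Why: Proposed new method: the chiral acid ionises 20 by loss of acetic acid to the contact ion pair of the aryl(aryloxy)oxocarbenium ion 22, the nucleophilic CH terminus of the ynol ether adds to its carbon (C2–C3) to give an O-ethyl ketenium ion, and the ring A carbon between O1 and the 5-silyloxy group attacks the ketenium carbon (C4–C4a) and loses its proton, which returns the catalyst; the closest known reaction types are the oxa-Povarov annulation of aryloxy oxocarbenium ions with alkenes and the enantioselective Brønsted-acid-catalysed Povarov reaction of N-aryl iminium ions, here extended to an ynol ether as a ketene equivalent under chiral-anion control. Ring C closes as a stepwise formal [4+2] of the 2-oxadiene C4a=C8a–O1=C2 with the alkyne, the second bond by a six-membered electrophilic aromatic substitution on the digonal ketenium carbon (6-exo-dig with respect to its C=O bond). The only new stereocentre, C2, is fixed in the irreversible C2–C3 bond formation, where the phosphoramidate counter-anion shields one face of the planar cation; the lavandulyl centre is too remote to interfere. The step needs acetate and not the phenoxide to leave (the carboxylate is the better leaving group and the aryloxy cation the more stable one), attack by the ynol ether and not by the two lavandulyl olefins (far higher nucleophilicity, and the olefins could reach the cation only through eight-membered transition states), and closure at a single ring carbon (the other position ortho to O1 carries the lavandulyl chain). Mild aqueous acid should then hydrolyse the enol ether 23 to the ketone without touching C2.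

Step 12
Reactants: 24 the tris-silyl flavanone from step 11
Product: 25 leachianone A
Conditions: Bu4NF, AcOH (1:1), THF, 0 °C
Reagents that add atoms: none
Why: Fluoride cleaves the three aryl silyl ethers, and the acetic acid buffer should prevent phenoxide-induced opening of ring C (which would racemise C2) while being too weak to cyclise the lavandulyl olefins onto the 7-OH.

**Compound list**
1 | (S)-4-benzyl-1,3-oxazolidin-2-one | O=C1OC[C@H](Cc2ccccc2)N1 | starting material
2 | 3-methylbut-2-enoyl chloride | CC(C)=CC(=O)Cl | starting material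
3 | lithium salt of 1 | [Li+].O=C1OC[C@H](Cc2ccccc2)[N-]1 | intermediate
4 | (S)-4-benzyl-3-(3-methylbut-2-enoyl)-1,3-oxazolidin-2-one | CC(C)=CC(=O)N1C(=O)OC[C@@H]1Cc1ccccc1 | intermediate
5 | 1-bromo-3-methylbut-2-ene | CC(C)=CCBr | starting material
6 | sodium (Z)-dienolate of 4 | [Na+].C=C(C)/C=C(\[O-])N1C(=O)OC[C@@H]1Cc1ccccc1 | intermediate
7 | (S)-4-benzyl-3-[(2S)-5-methyl-2-(prop-1-en-2-yl)hex-4-enoyl]-1,3-oxazolidin-2-one | C=C(C)[C@H](CC=C(C)C)C(=O)N1C(=O)OC[C@@H]1Cc1ccccc1 | intermediate
8 | (S)-lavandulol | C=C(C)[C@H](CC=C(C)C)CO | intermediate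
9 | (S)-lavandulyl iodide | C=C(C)[C@H](CC=C(C)C)CI | intermediate
10 | phloroglucinol | Oc1cc(O)cc(O)c1 | starting material
11 | 3,5-bis(tert-butyldimethylsilyloxy)phenol | CC(C)(C)[Si](C)(C)Oc1cc(O)cc(O[Si](C)(C)C(C)(C)C)c1 | intermediate
12 | 2-bromo-3,5-bis(tert-butyldimethylsilyloxy)phenol | CC(C)(C)[Si](C)(C)Oc1cc(O)c(Br)c(O[Si](C)(C)C(C)(C)C)c1 | intermediate
13 | (S)-lavandulylzinc iodide | C=C(C)[C@H](CC=C(C)C)C[Zn]I | intermediate
14 | 3,5-bis(tert-butyldimethylsilyloxy)-2-[(2R)-5-methyl-2-(prop-1-en-2-yl)hex-4-en-1-yl]phenol | C=C(C)[C@H](CC=C(C)C)Cc1c(O)cc(O[Si](C)(C)C(C)(C)C)cc1O[Si](C)(C)C(C)(C)C | intermediate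
15 | 4-hydroxy-2-methoxybenzoic acid | COc1cc(O)ccc1C(=O)O | starting material
16 | tert-butyldimethylsilyl 4-(tert-butyldimethylsilyloxy)-2-methoxybenzoate | COc1cc(O[Si](C)(C)C(C)(C)C)ccc1C(=O)O[Si](C)(C)C(C)(C)C | intermediate
17 | 4-(tert-butyldimethylsilyloxy)-2-methoxybenzoic acid | COc1cc(O[Si](C)(C)C(C)(C)C)ccc1C(=O)O | intermediate
18 | aryl benzoate of 14 and 17 | C=C(C)[C@H](CC=C(C)C)Cc1c(OC(=O)c2ccc(O[Si](C)(C)C(C)(C)C)cc2OC)cc(O[Si](C)(C)C(C)(C)C)cc1O[Si](C)(C)C(C)(C)C | intermediate
19 | diisobutylaluminium hemiacetal of 18 | C=C(C)[C@H](CC=C(C)C)Cc1c(OC(O[Al](CC(C)C)CC(C)C)c2ccc(O[Si](C)(C)C(C)(C)C)cc2OC)cc(O[Si](C)(C)C(C)(C)C)cc1O[Si](C)(C)C(C)(C)C | intermediate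
20 | alpha-acetoxy ether (acetal carbon as both epimers) | C=C(C)[C@H](CC=C(C)C)Cc1c(OC(OC(C)=O)c2ccc(O[Si](C)(C)C(C)(C)C)cc2OC)cc(O[Si](C)(C)C(C)(C)C)cc1O[Si](C)(C)C(C)(C)C | intermediate
21 | ethoxyacetylene | C#COCC | starting material
22 | aryl(aryloxy)oxocarbenium ion (counter-anion: the chiral phosphoramidate) | C=C(C)[C@H](CC=C(C)C)Cc1c([O+]=Cc2ccc(O[Si](C)(C)C(C)(C)C)cc2OC)cc(O[Si](C)(C)C(C)(C)C)cc1O[Si](C)(C)C(C)(C)C | intermediate
23 | (2S)-4-ethoxy-2H-chromene (enol ether of 24) | C=C(C)[C@H](CC=C(C)C)Cc1c(O[Si](C)(C)C(C)(C)C)cc(O[Si](C)(C)C(C)(C)C)c2c1O[C@H](c1ccc(O[Si](C)(C)C(C)(C)C)cc1OC)C=C2OCC | intermediate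
24 | (2S)-tris-silyl flavanone | C=C(C)[C@H](CC=C(C)C)Cc1c(O[Si](C)(C)C(C)(C)C)cc(O[Si](C)(C)C(C)(C)C)c2c1O[C@H](c1ccc(O[Si](C)(C)C(C)(C)C)cc1OC)CC2=O | intermediate
25 | leachianone A | C=C(C)[C@H](CC=C(C)C)Cc1c(O)cc(O)c2c1O[C@H](c1ccc(O)cc1OC)CC2=O | target

**Totals**
Total step count: 12. Longest linear sequence: 9 steps (1, 2, 3, 4, 7, 9, 10, 11, 12).

**Steps most likely to fail**

Step 11 (Proposed new method). Possible failure processes are: addition of the acid catalyst or of the liberated acetic acid to the ynol ether, capture of the ketenium ion by acetate before ring closure, protonation of the lavandulyl olefins, or poor facial discrimination in the ion pair. The fallback sets out from 20 and returns at 24, using known reaction types only. A Mukaiyama-type addition of 1-(tert-butyldimethylsilyloxy)-1-methoxyethene to the oxocarbenium ion from 20 (BF3·OEt2, CH2Cl2, −78 °C) would give the methyl 3-aryl-3-aryloxypropanoate F1 as both epimers. Neutral ester cleavage with Me3SnOH (1,2-dichloroethane, 70 °C) would give the acid F2. Intramolecular Friedel–Crafts acylation through the mixed anhydride (trifluoroacetic anhydride, CH2Cl2, 0 °C) would then close ring C to 24 together with its (2R)-epimer F3. The two are diastereomers because of the lavandulyl centre and would be separated by preparative HPLC; 24 goes on to step 12.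

Step 10. The tetrahedral aluminium hemiacetal may collapse with loss of the aluminium phenoxide before acetylation, followed by over-reduction, and the labile acetoxy ether may be lost on isolation. The fallback sets out from 14 and returns at 20. Commercial 4-hydroxy-2-methoxybenzaldehyde is silylated (TBSCl, imidazole, DMF) to the aldehyde F4. Acetyl chloride with catalytic ZnCl2 (CH2Cl2, −20 °C) adds across its C=O to give the alpha-chloro acetate F5. F5 then alkylates phenol 14 on oxygen (i-Pr2NEt, CH2Cl2, −40 → 0 °C), as in the preparation of acyloxyalkyl aryl ethers, to give 20 without a reduction.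

Step 7. The free phenol may protonate the alkylzinc, oxidative addition into the hindered, electron-rich C–Br bond may be slow, and beta-hydride elimination at the alkylpalladium stage toward the conjugated diene would cost the stereocentre. The fallback sets out from 12 and 17 and returns at 18. The order of the two unions is reversed: bromophenol 12 is first esterified with acid 17 (DCC, DMAP) to the bromo ester F6. F6 has no acidic proton and a less donating oxygen next to bromine. It is then coupled with 13 under the same palladium catalysis to give 18 directly, so that step 9 is no longer needed.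

Further compounds
F1 | step 11 | methyl 3-[4-(tert-butyldimethylsilyloxy)-2-methoxyphenyl]-3-(aryloxy)propanoate, aryl as in 14, both C3 epimers | C=C(C)[C@H](CC=C(C)C)Cc1c(OC(CC(=O)OC)c2ccc(O[Si](C)(C)C(C)(C)C)cc2OC)cc(O[Si](C)(C)C(C)(C)C)cc1O[Si](C)(C)C(C)(C)C
F2 | step 11 | 3-[4-(tert-butyldimethylsilyloxy)-2-methoxyphenyl]-3-(aryloxy)propanoic acid, aryl as in 14, both C3 epimers | C=C(C)[C@H](CC=C(C)C)Cc1c(OC(CC(=O)O)c2ccc(O[Si](C)(C)C(C)(C)C)cc2OC)cc(O[Si](C)(C)C(C)(C)C)cc1O[Si](C)(C)C(C)(C)C
F3 | step 11 | (2R)-epimer of 24 | C=C(C)[C@H](CC=C(C)C)Cc1c(O[Si](C)(C)C(C)(C)C)cc(O[Si](C)(C)C(C)(C)C)c2c1O[C@@H](c1ccc(O[Si](C)(C)C(C)(C)C)cc1OC)CC2=O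
F4 | step 10 | 4-(tert-butyldimethylsilyloxy)-2-methoxybenzaldehyde | COc1cc(O[Si](C)(C)C(C)(C)C)ccc1C=O
F5 | step 10 | chloro[4-(tert-butyldimethylsilyloxy)-2-methoxyphenyl]methyl acetate | COc1cc(O[Si](C)(C)C(C)(C)C)ccc1C(Cl)OC(C)=O
F6 | step 7 | 2-bromo-3,5-bis(tert-butyldimethylsilyloxy)phenyl 4-(tert-butyldimethylsilyloxy)-2-methoxybenzoate | COc1cc(O[Si](C)(C)C(C)(C)C)ccc1C(=O)Oc1cc(O[Si](C)(C)C(C)(C)C)cc(O[Si](C)(C)C(C)(C)C)c1Br
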